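**Plan** (benzofuran numbering: O1, C2 aryl, C3 methyl, C3a allyl, C4, C5 methoxy, C6 ketone, C7, C7a; ring A = carbocycle, ring B = oxygen heterocycle)
- Cuts, in order: O1–C7a (vinylogous ester back to a C6/C7a 1,3-diketone and the C2 alcohol), the C7a oxygen (back to the C7=C7a enone), then C7=C7a and C3a–C4 of ring A together, then C3a–allyl, then C2–C3.
- Enabling feature: the quaternary C3a lies next to C7a and γ to the C6 carbonyl, the pattern of a 4,4-disubstituted cyclohex-2-enone. Such a ring arises from an α-branched aldehyde (C7a formyl carbon, C3a α-carbon) and a vinyl ketone (C4–C7), and the C5 methoxy group sits on what is the α-carbon of that vinyl ketone.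
- Forward: C2–C3 by crotylboration, chain extension to the aldehyde, α-allylation; ring A by amine-catalysed Michael addition/aldol condensation with 3-methoxybut-3-en-2-one; ring B last, after C7a has been raised to the ketone level through the epoxy ketone.
- Stereochemistry: C2 and C3 from catalyst-controlled anti-crotylboration; C3a from the enamine face chosen by a chiral primary amine, with C3 as second element; C5 by thermodynamic equilibration in the last step.

Key step: step 7

Assumption: the (S)-phosphoric acid is taken to give the (1S)-carbinol in step 1; if that sense proves reversed, the antipodal acid is used with no other change. In step 7 whichever pseudoenantiomer of the amine delivers the drawn C3a configuration is taken.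

Step 1
Reactants: 1 3,4,5-trimethoxybenzaldehyde; 2 (E)-crotylboronic acid pinacol ester
Product: 4 (1S,2S)-2-methyl-1-(3,4,5-trimethoxyphenyl)but-3-en-1-ol, via O-boryl ether 3 (not isolated)
Conditions: (S)-3,3'-bis(2,4,6-triisopropylphenyl)-1,1'-binaphthyl-2,2'-diyl hydrogen phosphate (5 mol %), PhMe, 4 Å MS, −30 °C; H2O work-up
Reagents that add atoms: none
Why: chiral-phosphoric-acid-catalysed crotylboration through a closed chair (Zimmerman–Traxler) transition state, in which the (E)-geometry of 2 becomes the anti C2–C3 relationship and the catalyst selects the aldehyde face.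

Step 2
Reactants: 4 (1S,2S)-2-methyl-1-(3,4,5-trimethoxyphenyl)but-3-en-1-ol
Product: 5 tert-butyl{[(1S,2S)-2-methyl-1-(3,4,5-trimethoxyphenyl)but-3-en-1-yl]oxy}dimethylsilane
Conditions: TBSOTf, 2,6-lutidine, CH2Cl2, 0 °C
Reagents that add atoms: tert-butyldimethylsilyl triflate, CC(C)(C)[Si](C)(C)OS(=O)(=O)C(F)(F)F
Why: silylation of the hindered benzylic alcohol with the silyl triflate masks the C2 oxygen until ring B is closed.

Step 3
Reactants: 5 tert-butyl{[(1S,2S)-2-methyl-1-(3,4,5-trimethoxyphenyl)but-3-en-1-yl]oxy}dimethylsilane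
Product: 7 (3S,4S)-4-[(tert-butyldimethylsilyl)oxy]-3-methyl-4-(3,4,5-trimethoxyphenyl)butan-1-ol, via B-alkyl borane 6 (not isolated)
Conditions: 9-borabicyclo[3.3.1]nonane, THF, 0 °C → rt; then 3 M NaOH, 30% H2O2, 0 °C → rt
Reagents that add atoms: hydrogen peroxide, OO
Why: anti-Markovnikov hydroboration of the terminal alkene with a bulky borane and oxidation with retention give the primary alcohol, and no stereocentre is formed or touched.

Step 4
Reactants: 7 (3S,4S)-4-[(tert-butyldimethylsilyl)oxy]-3-methyl-4-(3,4,5-trimethoxyphenyl)butan-1-ol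
Product: 8 (3S,4S)-4-[(tert-butyldimethylsilyl)oxy]-3-methyl-4-(3,4,5-trimethoxyphenyl)butanal
Conditions: Dess–Martin periodinane, CH2Cl2, rt
Reagents that add atoms: none
Why: Dess–Martin oxidation stops at the aldehyde, whose α-carbon is a CH2 group, so nothing can epimerise.

Step 5
Reactants: 8 (3S,4S)-4-[(tert-butyldimethylsilyl)oxy]-3-methyl-4-(3,4,5-trimethoxyphenyl)butanal; 9 allyl bromide
Product: 13 (2RS,3S,4S)-4-[(tert-butyldimethylsilyl)oxy]-3-methyl-2-(prop-2-en-1-yl)-4-(3,4,5-trimethoxyphenyl)butanal (2R drawn), via N-cyclohexyl imine 10 (not isolated), via lithio azaenolate 11 (not isolated), via allylated imine 12 (not isolated)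
Conditions: (a) cyclohexylamine, MgSO4, CH2Cl2, rt, filtered and concentrated; (b) LiN(iPr)2, THF, −78 → 0 °C, then 9, −78 °C → rt; (c) AcOH/NaOAc buffer (pH 4.5), H2O/hexane, rt
Reagents that add atoms: water, O
Why: Stork metalloenamine alkylation, in which the lithiated imine is C-allylated once and buffered hydrolysis frees the aldehyde without loss of the silyl ether; the new α-centre is uncontrolled and need not be controlled, since step 7 makes it planar.

Step 6
Reactants: 14 3,3-dimethoxybutan-2-one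
Product: 15 3-methoxybut-3-en-2-one
Conditions: TsOH·H2O (1 mol %), hydroquinone (trace), neat, 140 °C, MeOH distilled off; then distillation
Reagents that add atoms: none
Why: acid-catalysed loss of methanol from the keto ketal (ketal cracking to the enol ether) is driven by removal of methanol, and the product is distilled directly into use.

Step 7
Reactants: 13 (2RS,3S,4S)-4-[(tert-butyldimethylsilyl)oxy]-3-methyl-2-(prop-2-en-1-yl)-4-(3,4,5-trimethoxyphenyl)butanal; 15 3-methoxybut-3-en-2-one
Product: 17 (4S,6R)-4-allyl-4-{(1S,2S)-1-[(tert-butyldimethylsilyl)oxy]-1-(3,4,5-trimethoxyphenyl)propan-2-yl}-6-methoxycyclohex-2-en-1-one (6R drawn; the 6S epimer is expected alongside), via keto aldehyde 16 (not isolated)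
Conditions: 9-amino-9-deoxy-epi-quinine or 9-amino-9-deoxy-epi-quinidine (C20H25N3O, 20 mol %, one pseudoenantiomer, chosen for the required enamine face), 2-fluorobenzoic acid (40 mol %), 15 (3 equiv, freshly distilled, added in portions), PhMe, 40 °C, then 60 °C
Reagents that add atoms: none
Why: Proposed new method: the primary ammonium salt condenses with 13 to a trisubstituted enamine in which C3a is planar, so both α-epimers feed one nucleophile, and this adds through C3a to the unsubstituted CH2 terminus of 15 (C3a–C4), hydrolysis giving keto aldehyde 16. The methyl ketone of 16 then attacks the non-enolisable formyl carbon C7a through its enamine or enol in a 6-(enolexo)-exo-trig aldol closure of ring A, and loss of water leaves the C7=C7a enone. The closest known reaction type is the chiral-primary-amine-catalysed Robinson annulation of α,α-disubstituted aldehydes with methyl vinyl ketone; what is new is the donor-substituted acceptor 15, expected to react because its β-carbon is unhindered and the same amine salt can activate the α-substituted enone as an iminium ion, and used fresh and in excess because it is a weaker electrophile that polymerises readily. C3a is set by the enamine face that the cinchona amine leaves open, with the neighbouring C3 centre as a second control element of uncertain intrinsic bias, whereas C5 arises by protonation next to an enolisable ketone and is expected as an epimer mixture that step 11 corrects. The step needs facial selectivity at C3a (catalyst) and site selectivity in the aldol, which the substrate secures: only the aldehyde forms an enamine rapidly, and only the C7 methyl group can reach C7a in a six-membered ring, since closure from C5 would give a cyclobutane.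

Step 8
Reactants: 17 (4S,6R)-4-allyl-4-{(1S,2S)-1-[(tert-butyldimethylsilyl)oxy]-1-(3,4,5-trimethoxyphenyl)propan-2-yl}-6-methoxycyclohex-2-en-1-one
Product: 18 (3R,5R)-5-allyl-5-{(1S,2S)-1-[(tert-butyldimethylsilyl)oxy]-1-(3,4,5-trimethoxyphenyl)propan-2-yl}-3-methoxy-7-oxabicyclo[4.1.0]heptan-2-one (epoxide carbons C1/C6 unassigned)
Conditions: t-BuOOH (decane solution), DBU, CH2Cl2, 0 °C → rt
Reagents that add atoms: tert-butyl hydroperoxide, CC(C)(C)OO
Why: Weitz–Scheffer-type nucleophilic epoxidation, in which the hydroperoxide anion adds only to the electron-poor C7=C7a bond and leaves the allyl group and the arene alone; the epoxide configuration is immaterial because C7 and C7a become trigonal or CH2 again, and the quaternary C3a excludes deconjugation.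

Step 9
Reactants: 18 (3R,5R)-5-allyl-5-{(1S,2S)-1-[(tert-butyldimethylsilyl)oxy]-1-(3,4,5-trimethoxyphenyl)propan-2-yl}-3-methoxy-7-oxabicyclo[4.1.0]heptan-2-one
Product: 19 (4R,6R)-4-allyl-4-{(1S,2S)-1-[(tert-butyldimethylsilyl)oxy]-1-(3,4,5-trimethoxyphenyl)propan-2-yl}-6-methoxycyclohexane-1,3-dione
Conditions: Pd(PPh3)4 (5 mol %), Ph2PCH2CH2PPh2 (5 mol %), PhMe, 90 °C
Reagents that add atoms: none
Why: the established phosphine–palladium isomerisation of α,β-epoxy ketones to β-diketones, in which zerovalent palladium opens the C7–O bond next to the carbonyl, β-hydride elimination removes the C7a hydrogen and reductive elimination returns the catalyst; the allyl group carries no leaving group and the silyl ether is inert.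

Step 10
Reactants: 19 (4R,6R)-4-allyl-4-{(1S,2S)-1-[(tert-butyldimethylsilyl)oxy]-1-(3,4,5-trimethoxyphenyl)propan-2-yl}-6-methoxycyclohexane-1,3-dione
Product: 21 (2S,3S,3aR,5RS)-3a-allyl-5-methoxy-3-methyl-2-(3,4,5-trimethoxyphenyl)-3,3a,4,5-tetrahydro-1-benzofuran-6(2H)-one, via hydroxy diketone 20 (not isolated)
Conditions: HF·pyridine, THF, 0 °C → rt; then TsOH·H2O (5 mol %), PhMe, 4 Å MS, 40 °C
Reagents that add atoms: none
Why: desilylation frees the C2 hydroxyl, which adds to the C7a carbonyl in a 5-exo-trig hemiketalisation (C6 is out of reach) and loses water under mild acid to the cyclic vinylogous ester, the usual enol etherification of a cyclic 1,3-dione; the C2–O bond is never broken, so C2 keeps its configuration.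

Step 11
Reactants: 21 (2S,3S,3aR,5RS)-3a-allyl-5-methoxy-3-methyl-2-(3,4,5-trimethoxyphenyl)-3,3a,4,5-tetrahydro-1-benzofuran-6(2H)-one
Product: 22 (2S,3S,3aR,5R)-3a-allyl-5-methoxy-3-methyl-2-(3,4,5-trimethoxyphenyl)-3,3a,4,5-tetrahydro-1-benzofuran-6(2H)-one
Conditions: NaOMe (0.2 equiv), MeOH, 0 °C → rt
Reagents that add atoms: none
Why: base-mediated epimerisation of C5 through the cross-conjugated enolate under thermodynamic control should favour the epimer with the methoxy group pseudo-equatorial and trans to the pseudo-axial C3a allyl group (no 1,3-diaxial contact on the sofa-shaped ring A); C2, C3 and C3a carry no acidic hydrogen and are untouched.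

**Compound list**
1 | 3,4,5-trimethoxybenzaldehyde | COc1cc(C=O)cc(OC)c1OC | starting material
2 | (E)-crotylboronic acid pinacol ester | C/C=C/CB1OC(C)(C)C(C)(C)O1 | starting material
3 | 2-{[(1S,2S)-2-methyl-1-(3,4,5-trimethoxyphenyl)but-3-en-1-yl]oxy}-4,4,5,5-tetramethyl-1,3,2-dioxaborolane | C=C[C@H](C)[C@H](OB1OC(C)(C)C(C)(C)O1)c1cc(OC)c(OC)c(OC)c1 | intermediate
4 | (1S,2S)-2-methyl-1-(3,4,5-trimethoxyphenyl)but-3-en-1-ol | C=C[C@H](C)[C@H](O)c1cc(OC)c(OC)c(OC)c1 | intermediate
5 | tert-butyl{[(1S,2S)-2-methyl-1-(3,4,5-trimethoxyphenyl)but-3-en-1-yl]oxy}dimethylsilane | C=C[C@H](C)[C@H](O[Si](C)(C)C(C)(C)C)c1cc(OC)c(OC)c(OC)c1 | intermediate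
6 | 9-{(3S,4S)-4-[(tert-butyldimethylsilyl)oxy]-3-methyl-4-(3,4,5-trimethoxyphenyl)butyl}-9-borabicyclo[3.3.1]nonane | C1CCC2CCCC1B2CC[C@H](C)[C@H](O[Si](C)(C)C(C)(C)C)c1cc(OC)c(OC)c(OC)c1 | intermediate
7 | (3S,4S)-4-[(tert-butyldimethylsilyl)oxy]-3-methyl-4-(3,4,5-trimethoxyphenyl)butan-1-ol | OCC[C@H](C)[C@H](O[Si](C)(C)C(C)(C)C)c1cc(OC)c(OC)c(OC)c1 | intermediate
8 | (3S,4S)-4-[(tert-butyldimethylsilyl)oxy]-3-methyl-4-(3,4,5-trimethoxyphenyl)butanal | O=CC[C@H](C)[C@H](O[Si](C)(C)C(C)(C)C)c1cc(OC)c(OC)c(OC)c1 | intermediate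
9 | allyl bromide | C=CCBr | starting material
10 | (E)-N-cyclohexyl imine of aldehyde 8 | C1CCCCC1/N=C/C[C@H](C)[C@H](O[Si](C)(C)C(C)(C)C)c1cc(OC)c(OC)c(OC)c1 | intermediate
11 | lithium azaenolate of imine 10 (N-lithio N-cyclohexyl enamide, C=C geometry unassigned) | [Li]N(C1CCCCC1)C=C[C@H](C)[C@H](O[Si](C)(C)C(C)(C)C)c1cc(OC)c(OC)c(OC)c1 | intermediate
12 | (E)-N-cyclohexyl imine of aldehyde 13 (α-epimers) | C=CCC(/C=N/C1CCCCC1)[C@H](C)[C@H](O[Si](C)(C)C(C)(C)C)c1cc(OC)c(OC)c(OC)c1 | intermediate
13 | (2RS,3S,4S)-4-[(tert-butyldimethylsilyl)oxy]-3-methyl-2-(prop-2-en-1-yl)-4-(3,4,5-trimethoxyphenyl)butanal (2R drawn) | C=CC[C@@H](C=O)[C@H](C)[C@H](O[Si](C)(C)C(C)(C)C)c1cc(OC)c(OC)c(OC)c1 | intermediate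
14 | 3,3-dimethoxybutan-2-one | CC(=O)C(C)(OC)OC | starting material
15 | 3-methoxybut-3-en-2-one | COC(=C)C(C)=O | intermediate
16 | (2R)-2-{(1S,2S)-1-[(tert-butyldimethylsilyl)oxy]-1-(3,4,5-trimethoxyphenyl)propan-2-yl}-4-methoxy-5-oxo-2-(prop-2-en-1-yl)hexanal (C4 epimers) | C=CC[C@@](C=O)(CC(OC)C(C)=O)[C@H](C)[C@H](O[Si](C)(C)C(C)(C)C)c1cc(OC)c(OC)c(OC)c1 | intermediate
17 | (4S,6R)-4-allyl-4-{(1S,2S)-1-[(tert-butyldimethylsilyl)oxy]-1-(3,4,5-trimethoxyphenyl)propan-2-yl}-6-methoxycyclohex-2-en-1-one (6R drawn, 6S epimer alongside) | C=CC[C@]1(C=CC(=O)[C@H](OC)C1)[C@H](C)[C@H](O[Si](C)(C)C(C)(C)C)c1cc(OC)c(OC)c(OC)c1 | intermediate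
18 | (3R,5R)-5-allyl-5-{(1S,2S)-1-[(tert-butyldimethylsilyl)oxy]-1-(3,4,5-trimethoxyphenyl)propan-2-yl}-3-methoxy-7-oxabicyclo[4.1.0]heptan-2-one (C1/C6 unassigned, 3R drawn) | C=CC[C@]1(C2OC2C(=O)[C@H](OC)C1)[C@H](C)[C@H](O[Si](C)(C)C(C)(C)C)c1cc(OC)c(OC)c(OC)c1 | intermediate
19 | (4R,6R)-4-allyl-4-{(1S,2S)-1-[(tert-butyldimethylsilyl)oxy]-1-(3,4,5-trimethoxyphenyl)propan-2-yl}-6-methoxycyclohexane-1,3-dione (6R drawn) | C=CC[C@]1(C(=O)CC(=O)[C@H](OC)C1)[C@H](C)[C@H](O[Si](C)(C)C(C)(C)C)c1cc(OC)c(OC)c(OC)c1 | intermediate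
20 | (4R,6R)-4-allyl-4-[(1S,2S)-1-hydroxy-1-(3,4,5-trimethoxyphenyl)propan-2-yl]-6-methoxycyclohexane-1,3-dione (6R drawn) | C=CC[C@]1(C(=O)CC(=O)[C@H](OC)C1)[C@H](C)[C@H](O)c1cc(OC)c(OC)c(OC)c1 | intermediate
21 | (2S,3S,3aR,5RS)-3a-allyl-5-methoxy-3-methyl-2-(3,4,5-trimethoxyphenyl)-3,3a,4,5-tetrahydro-1-benzofuran-6(2H)-one (C5 epimers, C5 left open) | C=CC[C@]12CC(OC)C(=O)C=C1O[C@H](c1cc(OC)c(OC)c(OC)c1)[C@H]2C | intermediate
22 | (2S,3S,3aR,5R)-3a-allyl-5-methoxy-3-methyl-2-(3,4,5-trimethoxyphenyl)-3,3a,4,5-tetrahydro-1-benzofuran-6(2H)-one | C=CC[C@]12C[C@@H](OC)C(=O)C=C1O[C@H](c1cc(OC)c(OC)c(OC)c1)[C@H]2C | target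

Total step count: 11. Longest linear sequence: 10 steps (steps 1–5 and 7–11); step 6 is a one-step side branch.

**Steps most likely to fail**

Step 7. The donor-substituted vinyl ketone may polymerise or hydrolyse to butane-2,3-dione faster than the hindered enamine adds to it, and the enamine face selection may be low. The fallback sets out from 13 and returns at 17. The same amine salt and methyl vinyl ketone (the known annulation of α,α-disubstituted aldehydes) should give the des-methoxy cyclohexenone F1. Kinetic α'-enolisation (LiN(SiMe3)2, THF, −78 °C) and oxidation with 3-phenyl-2-(phenylsulfonyl)oxaziridine should give the α'-hydroxy enone F2. O-methylation (MeOTf, 2,6-di-tert-butylpyridine, CH2Cl2) then gives 17 as the same C6 epimer mixture.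

Step 9. The palladium enolate may fail to undergo β-hydride elimination at the neopentyl C7a–H, or a palladium hydride may move the allyl double bond. The fallback sets out from 18 and returns at 19. Reductive opening of the epoxy ketone at C7 with sodium phenylselenide generated from (PhSe)2 and NaBH4 (EtOH, AcOH, 0 °C) should give the β-hydroxy ketone F3, which leaves the α-methoxy group alone. Dess–Martin oxidation of the C7a carbinol then gives 19.

Step 8. The hydroperoxide anion may attack the β-carbon next to the quaternary centre too slowly, with base-induced degradation of the α-methoxy ketone taking over. The fallback sets out from 17 and returns at 21, passing by 18–20. Conjugate addition of thiophenol (PhSH, Et3N, CH2Cl2) should give the β-phenylthio ketone F4. Chlorination at sulfur-bearing C7a with N-chlorosuccinimide and loss of HCl should give the β-phenylthio enone F5. Bu4NF in THF then removes the silyl group, and the C2 alkoxide displaces thiolate at C7a by addition–elimination to give 21.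

**Further compounds**
F1 | step 7 | (4R)-4-allyl-4-{(1S,2S)-1-[(tert-butyldimethylsilyl)oxy]-1-(3,4,5-trimethoxyphenyl)propan-2-yl}cyclohex-2-en-1-one | C=CC[C@]1(C=CC(=O)CC1)[C@H](C)[C@H](O[Si](C)(C)C(C)(C)C)c1cc(OC)c(OC)c(OC)c1
F2 | step 7 | (4S,6RS)-4-allyl-4-{(1S,2S)-1-[(tert-butyldimethylsilyl)oxy]-1-(3,4,5-trimethoxyphenyl)propan-2-yl}-6-hydroxycyclohex-2-en-1-one | C=CC[C@]1(C=CC(=O)C(O)C1)[C@H](C)[C@H](O[Si](C)(C)C(C)(C)C)c1cc(OC)c(OC)c(OC)c1
F3 | step 9 | (2R,4R)-4-allyl-4-{(1S,2S)-1-[(tert-butyldimethylsilyl)oxy]-1-(3,4,5-trimethoxyphenyl)propan-2-yl}-5-hydroxy-2-methoxycyclohexan-1-one (C5 unassigned) | C=CC[C@]1(C(O)CC(=O)[C@H](OC)C1)[C@H](C)[C@H](O[Si](C)(C)C(C)(C)C)c1cc(OC)c(OC)c(OC)c1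
F4 | step 8 | (2R,4R)-4-allyl-4-{(1S,2S)-1-[(tert-butyldimethylsilyl)oxy]-1-(3,4,5-trimethoxyphenyl)propan-2-yl}-2-methoxy-5-(phenylsulfanyl)cyclohexan-1-one (C5 unassigned) | C=CC[C@]1(C(Sc2ccccc2)CC(=O)[C@H](OC)C1)[C@H](C)[C@H](O[Si](C)(C)C(C)(C)C)c1cc(OC)c(OC)c(OC)c1
F5 | step 8 | (4R,6R)-4-allyl-4-{(1S,2S)-1-[(tert-butyldimethylsilyl)oxy]-1-(3,4,5-trimethoxyphenyl)propan-2-yl}-6-methoxy-3-(phenylsulfanyl)cyclohex-2-en-1-one | C=CC[C@]1(C(Sc2ccccc2)=CC(=O)[C@H](OC)C1)[C@H](C)[C@H](O[Si](C)(C)C(C)(C)C)c1cc(OC)c(OC)c(OC)c1
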